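The numbers in the tables were computed on assumed constants; the scatter is artificial.

If the solid gives way at a steady pace and both the reagent and the load of the solution between solid and target hold steady (a quasi-steady state), each point of solid lost pays a fixed share into target.

all flasks: solid substrate 0.19 M
- Friday's: reagent 2.5 equiv; protic impurity 4.8 mM; run made earlier
- Monday's: reagent 2.5 equiv; protic impurity 7.1 mM; run made earlier
- Wednesday's: reagent 5 equiv; protic impurity 9.5 mM; run made earlier
- flask: reagent 2.50 equiv; protic impurity 9.50 mM; time 2.0 d

| run | time / h | target / % | solid substrate / % |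
|---|---|---|---|
| Friday's | 1.50 | 1.1 | 97.3 |
| Friday's | 4.00 | 1.6 | 90.1 |
| Friday's | 8.00 | 3.2 | 83.9 |
| Friday's | 12.0 | 5.0 | 78.1 |
| Friday's | 20.0 | 12.5 | 66.1 |
| Friday's | 25.0 | 16.4 | 60.2 |
| Friday's | 30.0 | 21.5 | 53.9 |
| Monday's | 2.50 | 0.3 | 93.0 |
| Monday's | 4.00 | 1.2 | 89.8 |
| Monday's | 5.00 | 2.3 | 88.1 |
| Monday's | 8.00 | 4.8 | 83.4 |
| Monday's | 12.0 | 5.9 | 78.0 |
| Monday's | 20.0 | 13.6 | 66.2 |
| Monday's | 30.0 | 20.5 | 50.6 |
| Wednesday's | 6.00 | 4.4 | 86.0 |
| Wednesday's | 12.0 | 11.5 | 76.1 |
| Wednesday's | 15.0 | 14.9 | 71.3 |
| Wednesday's | 25.0 | 26.5 | 55.6 |
| Wednesday's | 30.0 | 32.9 | 46.5 |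

(each reading ± 1 percentage point)

- solid, in amounts per volume of the solution: solid substrate
- at the start none of the solid substrate is in solution

* how much target there is at 2.0 d, in percent of the solid substrate charged
* the change that raises the amount of target at 2.0 d, in percent of the solid substrate charged most ("none" if none brings more than 2 percentage points) (ash / oak / cedar / none)
* amount of target at 2.0 d, in percent of the solid substrate charged, after oak

- ash: doubling the dissolution coefficient of the solid substrate, all else as stated
- oak: doubling the amount of reagent, all else as stated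
- cedar: doubling the solubility of the solid substrate, all else as stated

What is that share? Between 12.0 h and 30.0 h, Friday's and Monday's runs lost on average 25.8% of the charge as solid and gained 15.5% as target, so the share of lost solid that reaches target, a selectivity, reads 60.3%.

May the two runs be pooled? Their target at 30.0 h differs by 1 percentage point, within the scatter of 1 point, so I pool them and treat the flask alike, although its 9.50 mM of impurity stood earlier only in Wednesday's run, at 5 equiv of reagent.

How far does the share carry? The flask's last 18.0 h match that stretch, and repeating the loss leaves 26.4% solid, so on this reckoning solid remains in the flask at 2.0 d. My reckoning is 21.0% plus the share of that loss, 36.6%.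

What does reagent do? Wednesday's run, at 5 equiv, reads a higher share over the same stretch, 72.3%, and repeating its gain gives 54.3% after oak. No earlier run varied dissolution or solubility, so their shares stand unread, and I commit to oak.

The forecast gives 39%, 56% after oak, and cedar, holding that with doubled solubility “the solid runs out near 34 h”. My 36.6% and 54.3% lie below its numbers, and my choice differs.

The flask gives 35.0% target, 53.8% after oak, and the best change is oak.

solid substrate ⇌ dissolved substrate, rate k1*(cs1 - [dissolved substrate]) while solid is left; crystals form when [dissolved substrate] > cs1 (solubility = 0.0660 M, k = 0.0554 h⁻¹); solid substrate → decomposition product (k = 2.83 × 10⁻⁵ h⁻¹); 2 dissolved substrate → side product (k = 1.75 M⁻¹ h⁻¹); dissolved substrate + reagent → target (k = 0.192 M⁻¹ h⁻¹); solid substrate + protic impurity → quenched substrate (k = 1.73 M⁻¹ h⁻¹) Oak adds 19 points, more than ash with 11 points or cedar with 9.5 points. At 2.00 d the flask still holds 25.5% solid and 9.66% dissolved substrate, and the share of 60.3% on these, added to its target, comes to 56.2%. The same flask read at 8.0 d, with solid at 0% and dissolved substrate at 0%, holds 55.6% target.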